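The chain is built by two Wittig couplings (ring C15 salt + C25 apo-lycopenal; the latter from a ψ-end C15 salt and C10 dialdehyde). Everything rests on the ring end: the cyclopentane C2–C6 (carotenoid numbering), whose C6 lies between C5(OH)CH3 and C2–isopropenyl, is made by contracting a p-menthane six-membered ring that still contains C7. A bromide-relayed epoxide-to-aldehyde rearrangement of a 2,3-epoxy-p-menth-8-en-1-ol silyl ether (from (+)-2-carene) expels C7 as the formyl carbon and, by double inversion, sets C6 with CHO cis to isopropenyl and C5-methyl, trans to the C5 oxygen. It exploits the position of C6 between C5 and C2: either epoxide carbon can be the migration terminus, and both modes converge.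

Key step: step 5

Remarks on the chemistry: carotenoid numbering is used for the target (ring C2–C6, C7 the first chain carbon). Commercial pseudoionone is treated as its (3E,5E)-isomer; minor Z material is expected to be lost when salt 15 is crystallised. The carbinol centres of 10 and 14 form as mixtures and are destroyed in the following step.

Step 1
Reactants: 1 (+)-2-carene
Product: 2 (+)-trans-2-carene oxide
Conditions: mCPBA (1.1 equiv), NaHCO3, CH2Cl2, 0 °C
Reagents that add atoms: 3-chloroperoxybenzoic acid, O=C(OO)c1cccc(Cl)c1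
Why: Prilezhaev epoxidation of the trisubstituted ring alkene; the peracid should approach the face opposite the gem-dimethylcyclopropane bridge, which sets both oxirane centres, and the bicarbonate buffer protects the acid-labile vinylcyclopropane-derived epoxide.

Step 2
Reactants: 2 (+)-trans-2-carene oxide
Product: 3 (1R,4R)-p-mentha-2,8-dien-1-ol
Conditions: TiO(OH)2 (metatitanic acid, cat.), toluene, reflux
Reagents that add atoms: none
Why: Acid-catalysed cyclopropylcarbinyl-to-homoallyl ring opening: ionisation of the oxirane C–O bond next to the cyclopropane is assisted by cleavage of the adjacent cyclopropane bond and the tertiary cation loses a methyl proton to give isopropenyl, so the carane becomes a p-menthane while the tertiary C–O bond and the ring–C(CH3)2 bond stay intact, which relays the anti epoxide geometry into OH trans to isopropenyl (CH3 cis).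

Step 3
Reactants: 3 (1R,4R)-p-mentha-2,8-dien-1-ol
Product: 4 (1S,2R,5S,6S)-2-methyl-5-(prop-1-en-2-yl)-7-oxabicyclo[4.1.0]heptan-2-ol
Conditions: VO(acac)2 (2 mol %), t-BuOOH (1.3 equiv, decane), CH2Cl2, 0 °C to rt
Reagents that add atoms: tert-butyl hydroperoxide, CC(C)(C)OO
Why: Hydroxyl-directed vanadium-catalysed epoxidation: the vanadate ester of the tertiary allylic alcohol delivers oxygen to the ring alkene on the OH face (also the face away from CH3 and isopropenyl), setting both oxirane centres cis to OH, and leaves the unactivated isopropenyl alkene alone.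

Step 4
Reactants: 4 (1S,2R,5S,6S)-2-methyl-5-(prop-1-en-2-yl)-7-oxabicyclo[4.1.0]heptan-2-ol
Product: 5 triethyl{[(1S,2R,5S,6S)-2-methyl-5-(prop-1-en-2-yl)-7-oxabicyclo[4.1.0]heptan-2-yl]oxy}silane
Conditions: Et3SiOTf (1.3 equiv), 2,6-lutidine (2 equiv), CH2Cl2, −78 to −20 °C
Reagents that add atoms: triethylsilyl trifluoromethanesulfonate, CC[Si](CC)(CC)OS(=O)(=O)C(F)(F)F
Why: Silyl triflate silylation of a hindered tertiary alcohol with a non-nucleophilic base at low temperature, which the oxirane should survive; the cap is needed so that the tertiary oxygen cannot act as an alkoxide in step 5 and the product cannot undergo retro-aldol cleavage.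

Step 5
Reactants: 5 triethyl{[(1S,2R,5S,6S)-2-methyl-5-(prop-1-en-2-yl)-7-oxabicyclo[4.1.0]heptan-2-yl]oxy}silane
Product: 8 (1R,2R,5R)-2-methyl-5-(prop-1-en-2-yl)-2-[(triethylsilyl)oxy]cyclopentane-1-carbaldehyde, via lithium bromohydrin alkoxide 6 (not isolated), via regioisomeric lithium bromohydrin alkoxide 7 (not isolated)
Conditions: LiBr (0.5 equiv), HMPA (0.5 equiv), toluene, 80 °C; cold neutral work-up, used crude
Reagents that add atoms: none
Why: The lithium-coordinated oxirane of 5 should be opened anti by bromide to the trans-bromohydrin alkoxides 6 and 7, which after ring flip hold C–Br equatorial and antiperiplanar to a ring C–C bond; the alkoxide then pushes that bond onto the bromide-bearing carbon with loss of bromide (the silyloxy-bearing carbon migrates in 6, the isopropenyl-bearing carbon in 7), so the carbinol carbon leaves the ring as CHO and both regioisomers converge on 8. The closest known reaction type is the lithium-halide-catalysed epoxide-to-carbonyl rearrangement of cyclohexene oxides to cyclopentanecarbaldehydes through halohydrin salts, a semipinacol ring contraction. The cyclopentane is closed by a suprafacial 1,2-alkyl shift with retention at the migrating carbon, not by an exo or endo cyclisation. The only new stereocentre, the formyl-bearing carbon, is fixed by two successive inversions at the same carbon (bromide anti to the oxirane oxygen, then the migrating carbon anti to bromide), which places CHO on the face opposite the former oxirane oxygen, that is cis to isopropenyl and to the methyl and trans to OSiEt3; the other two centres are untouched or migrate with retention. The step needs the halide relay to outrun a direct Lewis-acid Meinwald shift (which would give the epimeric aldehyde) and a hydride shift (ketone); a weakly Lewis acidic but strongly nucleophilic LiBr–HMPA system, the trans-bromohydrin geometry (no antiperiplanar hydrogen on the carbinol carbon, the diaxial conformer only re-closing to 5) and the silyl cap on the tertiary oxygen should secure this. Work-up is kept neutral and cold because the all-cis aldehyde is the kinetic epimer.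

Step 6
Reactants: 8 (1R,2R,5R)-2-methyl-5-(prop-1-en-2-yl)-2-[(triethylsilyl)oxy]cyclopentane-1-carbaldehyde
Product: 9 (E)-4-[(1R,2R,5R)-2-methyl-5-(prop-1-en-2-yl)-2-[(triethylsilyl)oxy]cyclopentyl]but-3-en-2-one
Conditions: Ph3P=CHC(O)CH3 (2.5 equiv), toluene, 80 °C
Reagents that add atoms: 1-(triphenylphosphoranylidene)propan-2-one, CC(=O)C=P(c1ccccc1)(c1ccccc1)c1ccccc1
Why: Wittig olefination with a stabilised, essentially non-basic ylide should give the (E)-enone (C7=C8) without a base that could epimerise the formyl-bearing centre.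

Step 7
Reactants: 9 (E)-4-[(1R,2R,5R)-2-methyl-5-(prop-1-en-2-yl)-2-[(triethylsilyl)oxy]cyclopentyl]but-3-en-2-one
Product: 10 (1E)-3-methyl-1-[(1R,2R,5R)-2-methyl-5-(prop-1-en-2-yl)-2-[(triethylsilyl)oxy]cyclopentyl]penta-1,4-dien-3-ol (both C3 epimers)
Conditions: CH2=CHMgBr (1.5 equiv), THF, −30 to 0 °C; then H2O
Reagents that add atoms: vinylmagnesium bromide, C=C[Mg]Br
Why: Grignard 1,2-addition to the methyl ketone of the enone, as in vinyl-ionol preparations; the new carbinol centre forms unselectively and is destroyed in step 8.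

Step 8
Reactants: 10 (1E)-3-methyl-1-[(1R,2R,5R)-2-methyl-5-(prop-1-en-2-yl)-2-[(triethylsilyl)oxy]cyclopentyl]penta-1,4-dien-3-ol
Product: 12 [(2E,4E)-5-[(1R,2R,5R)-2-hydroxy-2-methyl-5-(prop-1-en-2-yl)cyclopentyl]-3-methylpenta-2,4-dien-1-yl]triphenylphosphonium bromide, via silyl-protected phosphonium bromide 11 (not isolated)
Conditions: PPh3·HBr (1.3 equiv), MeOH, 0 °C to rt; precipitation from EtOAc/Et2O
Reagents that add atoms: triphenylphosphine hydrobromide, [Br-].c1ccc(cc1)[PH+](c1ccccc1)c1ccccc1
Why: Acid-mediated SN1-type allylic substitution with transposition: the bis-allylic tertiary carbinol ionises to a pentadienyl cation that PPh3 captures at the terminus to give the conjugated (2E,4E)-dienyl salt (thermodynamic geometry), and the same methanolic HBr should methanolyse the triethylsilyl ether while the non-allylic tertiary ring alcohol does not ionise.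

Step 9
Reactants: 13 (3E,5E)-pseudoionone
Product: 14 (4E,6E)-3,7,11-trimethyldodeca-1,4,6,10-tetraen-3-ol (racemic)
Conditions: CH2=CHMgBr (1.3 equiv), THF, −20 to 0 °C; then H2O
Reagents that add atoms: vinylmagnesium bromide, C=C[Mg]Br
Why: Grignard 1,2-addition to the dienone carbonyl; the carbinol centre is racemic and is removed in step 10.

Step 10
Reactants: 14 (4E,6E)-3,7,11-trimethyldodeca-1,4,6,10-tetraen-3-ol
Product: 15 [(2E,4E,6E)-3,7,11-trimethyldodeca-2,4,6,10-tetraen-1-yl]triphenylphosphonium bromide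
Conditions: PPh3·HBr (1.05 equiv), MeOH, rt; crystallisation
Reagents that add atoms: triphenylphosphine hydrobromide, [Br-].c1ccc(cc1)[PH+](c1ccccc1)c1ccccc1
Why: The same acid-mediated allylic substitution with transposition as in step 8, giving the conjugated all-E trienyl phosphonium salt after crystallisation.

Step 11
Reactants: 15 [(2E,4E,6E)-3,7,11-trimethyldodeca-2,4,6,10-tetraen-1-yl]triphenylphosphonium bromide; 16 (2E,4E,6E)-2,7-dimethylocta-2,4,6-trienedial
Product: 18 apo-12'-lycopenal, (2E,4E,6E,8E,10E,12E,14E)-2,7,11,15,19-pentamethylicosa-2,4,6,8,10,12,14,18-octaenal, via ψ-end ylide 17 (not isolated)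
Conditions: NaOMe (1.05 equiv), 16 (2.5 equiv), CH2Cl2/MeOH, 0 °C to rt; then I2 (1 mol %), hexane, visible light
Reagents that add atoms: none
Why: Wittig olefination with a semi-stabilised allylic ylide; the excess of dialdehyde should secure mono-condensation, and iodine-catalysed equilibration should convert the Z isomer at the new double bond into the all-E aldehyde.

Step 12
Reactants: 12 [(2E,4E)-5-[(1R,2R,5R)-2-hydroxy-2-methyl-5-(prop-1-en-2-yl)cyclopentyl]-3-methylpenta-2,4-dien-1-yl]triphenylphosphonium bromide; 18 apo-12'-lycopenal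
Product: 20 CNP0222499.3, (1R,2R,3R)-2-[(1E,3E,5E,7E,9E,11E,13E,15E,17E,19E)-3,7,12,16,20,24-hexamethylpentacosa-1,3,5,7,9,11,13,15,17,19,23-undecaen-1-yl]-1-methyl-3-(prop-1-en-2-yl)cyclopentan-1-ol, via ring-end ylide 19 (not isolated)
Conditions: NaOMe (1.3 equiv), CH2Cl2/MeOH, rt, argon, dark; then I2 (cat.), hexane/benzene, visible light, rt; crystallisation
Reagents that add atoms: none
Why: Wittig olefination forming C11=C12 in the presence of the free tertiary alcohol (as is usual for hydroxylated carotenoid end groups); the E/Z mixture at the new bond should equilibrate to the all-E polyene, and no stereocentre is touched.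

Compound list
1 | (+)-2-carene, (1S,6R)-3,7,7-trimethylbicyclo[4.1.0]hept-2-ene | CC1=C[C@H]2[C@@H](CC1)C2(C)C | starting material
2 | (+)-trans-2-carene oxide: 2,3-epoxide of 1 with the oxirane oxygen on the ring face opposite the C(CH3)2 bridge | C[C@@]12CC[C@@H]3[C@H]([C@@H]1O2)C3(C)C | intermediate
3 | (1R,4R)-1-methyl-4-(prop-1-en-2-yl)cyclohex-2-en-1-ol (p-mentha-2,8-dien-1-ol; OH trans to isopropenyl, CH3 cis) | C=C(C)[C@@H]1CC[C@@](C)(O)C=C1 | intermediate
4 | (1S,2R,5S,6S)-2-methyl-5-(prop-1-en-2-yl)-7-oxabicyclo[4.1.0]heptan-2-ol (oxirane cis to OH, trans to isopropenyl) | C=C(C)[C@@H]1CC[C@@](C)(O)[C@H]2O[C@@H]12 | intermediate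
5 | triethyl{[(1S,2R,5S,6S)-2-methyl-5-(prop-1-en-2-yl)-7-oxabicyclo[4.1.0]heptan-2-yl]oxy}silane | C=C(C)[C@@H]1CC[C@@](C)(O[Si](CC)(CC)CC)[C@H]2O[C@@H]12 | intermediate
6 | lithium 2-bromo-6-methyl-3-(prop-1-en-2-yl)-6-[(triethylsilyl)oxy]cyclohexan-1-olate (Br cis to the neighbouring isopropenyl; O– trans to Br, cis to OSiEt3; formed in situ) | C=C(C)[C@@H]1CC[C@@](C)(O[Si](CC)(CC)CC)[C@@H]([O-])[C@@H]1Br.[Li+] | intermediate
7 | lithium 2-bromo-3-methyl-6-(prop-1-en-2-yl)-3-[(triethylsilyl)oxy]cyclohexan-1-olate (Br cis to the neighbouring CH3; O– trans to Br and to isopropenyl; formed in situ) | C=C(C)[C@@H]1CC[C@@](C)(O[Si](CC)(CC)CC)[C@H](Br)[C@H]1[O-].[Li+] | intermediate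
8 | (1R,2R,5R)-2-methyl-5-(prop-1-en-2-yl)-2-[(triethylsilyl)oxy]cyclopentane-1-carbaldehyde (CHO cis to isopropenyl and CH3) | C=C(C)[C@@H]1CC[C@@](C)(O[Si](CC)(CC)CC)[C@@H]1C=O | intermediate
9 | (E)-4-[(1R,2R,5R)-2-methyl-5-(prop-1-en-2-yl)-2-[(triethylsilyl)oxy]cyclopentyl]but-3-en-2-one | C=C(C)[C@@H]1CC[C@@](C)(O[Si](CC)(CC)CC)[C@@H]1/C=C/C(C)=O | intermediate
10 | (1E)-3-methyl-1-[(1R,2R,5R)-2-methyl-5-(prop-1-en-2-yl)-2-[(triethylsilyl)oxy]cyclopentyl]penta-1,4-dien-3-ol (C3 epimers) | C=C(C)[C@@H]1CC[C@@](C)(O[Si](CC)(CC)CC)[C@@H]1/C=C/C(C)(O)C=C | intermediate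
11 | [(2E,4E)-3-methyl-5-[(1R,2R,5R)-2-methyl-5-(prop-1-en-2-yl)-2-[(triethylsilyl)oxy]cyclopentyl]penta-2,4-dien-1-yl]triphenylphosphonium bromide (formed in situ) | C=C(C)[C@@H]1CC[C@@](C)(O[Si](CC)(CC)CC)[C@@H]1/C=C/C(C)=C/C[P+](c1ccccc1)(c1ccccc1)c1ccccc1.[Br-] | intermediate
12 | [(2E,4E)-5-[(1R,2R,5R)-2-hydroxy-2-methyl-5-(prop-1-en-2-yl)cyclopentyl]-3-methylpenta-2,4-dien-1-yl]triphenylphosphonium bromide | C=C(C)[C@@H]1CC[C@@](C)(O)[C@@H]1/C=C/C(C)=C/C[P+](c1ccccc1)(c1ccccc1)c1ccccc1.[Br-] | intermediate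
13 | (3E,5E)-pseudoionone, (3E,5E)-6,10-dimethylundeca-3,5,9-trien-2-one | CC(C)=CCC/C(C)=C/C=C/C(C)=O | starting material
14 | (4E,6E)-3,7,11-trimethyldodeca-1,4,6,10-tetraen-3-ol (racemic) | CC(C)=CCC/C(C)=C/C=C/C(C)(O)C=C | intermediate
15 | [(2E,4E,6E)-3,7,11-trimethyldodeca-2,4,6,10-tetraen-1-yl]triphenylphosphonium bromide | CC(C)=CCC/C(C)=C/C=C/C(C)=C/C[P+](c1ccccc1)(c1ccccc1)c1ccccc1.[Br-] | intermediate
16 | (2E,4E,6E)-2,7-dimethylocta-2,4,6-trienedial (C10 dialdehyde) | O=C/C(C)=C/C=C/C=C(C)/C=O | starting material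
17 | [(2E,4E,6E)-3,7,11-trimethyldodeca-2,4,6,10-tetraen-1-ylidene]triphenylphosphorane (formed in situ) | CC(C)=CCC/C(C)=C/C=C/C(C)=C/C=P(c1ccccc1)(c1ccccc1)c1ccccc1 | intermediate
18 | apo-12'-lycopenal, (2E,4E,6E,8E,10E,12E,14E)-2,7,11,15,19-pentamethylicosa-2,4,6,8,10,12,14,18-octaenal | O=C/C(C)=C/C=C/C=C(C)/C=C/C=C(C)/C=C/C=C(\C)CCC=C(C)C | intermediate
19 | [(2E,4E)-5-[(1R,2R,5R)-2-hydroxy-2-methyl-5-(prop-1-en-2-yl)cyclopentyl]-3-methylpenta-2,4-dien-1-ylidene]triphenylphosphorane (formed in situ) | C=C(C)[C@@H]1CC[C@@](C)(O)[C@@H]1/C=C/C(C)=C/C=P(c1ccccc1)(c1ccccc1)c1ccccc1 | intermediate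
20 | CNP0222499.3, (1R,2R,3R)-2-[(1E,3E,5E,7E,9E,11E,13E,15E,17E,19E)-3,7,12,16,20,24-hexamethylpentacosa-1,3,5,7,9,11,13,15,17,19,23-undecaen-1-yl]-1-methyl-3-(prop-1-en-2-yl)cyclopentan-1-ol | C=C(C)[C@@H]1CC[C@@](C)(O)[C@@H]1/C=C/C(C)=C/C=C/C(C)=C/C=C/C=C(C)/C=C/C=C(C)/C=C/C=C(\C)CCC=C(C)C | target

Total step count: 12. Longest linear sequence: 9 steps (steps 1–8 and 12, from 1).

Steps most likely to fail

Step 5. Bromide attack on the doubly flanked oxirane may be slower than lithium-promoted ionisation, so that a direct Meinwald shift (formyl group on the wrong face) or a hydride shift to a ketone competes; the all-cis aldehyde may also epimerise on prolonged heating. The fallback sets out from 5 and returns at 8, and splits the relay into two discrete operations with a different trigger. Epoxide 5 would be opened with MgI2·OEt2 in Et2O/toluene at −40 °C to the trans-iodohydrin 2-iodo-6-methyl-3-(prop-1-en-2-yl)-6-[(triethylsilyl)oxy]cyclohexan-1-ol F1 (iodine cis to the neighbouring isopropenyl, OH trans to iodine), together with its regioisomer 2-iodo-3-methyl-6-(prop-1-en-2-yl)-3-[(triethylsilyl)oxy]cyclohexan-1-ol F2 (iodine cis to the neighbouring methyl). After isolation the mixture would be treated with AgBF4 and 2,6-di-tert-butylpyridine in CH2Cl2 at −40 to 0 °C. Silver should abstract iodide while the antiperiplanar ring bond migrates (silver-triggered iodohydrin semipinacol ring contraction), both isomers giving 8 at low temperature.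

Step 6. Slow olefination of the hindered formyl group may let the formyl-bearing centre epimerise (the all-cis aldehyde is the less stable epimer) or the β-silyloxy group eliminate. The fallback sets out from 8 and returns at 9, and replaces carbonyl olefination by a cross-coupling. Takai olefination of 8 (CrCl2, CHI3, THF, 0 °C) should give the (E)-vinyl iodide triethyl{[2-[(E)-2-iodoethenyl]-1-methyl-3-(prop-1-en-2-yl)cyclopentyl]oxy}silane F3 (ring centres as in 8). Stille coupling with tributyl(1-ethoxyvinyl)stannane (Pd(PPh3)4, zerovalent palladium, CuI, DMF, rt) should give the 2-ethoxydiene {[2-[(1E)-3-ethoxybuta-1,3-dien-1-yl]-1-methyl-3-(prop-1-en-2-yl)cyclopentyl]oxy}triethylsilane F4. Brief hydrolysis of the enol ether (PPTS, wet acetone, 0 °C) should then deliver enone 9.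

Step 8. The acid may ionise or cyclise the tertiary ring alcohol, the silyl ether may be only partly methanolysed, or the 2,3-double-bond geometry may scramble during cation capture. The fallback sets out from 9 (and uses 18) and returns at 20; it reverses the polarity of the last coupling so that the ring half never meets acid.
- Ring half: Horner–Wadsworth–Emmons reaction of 9 with diethyl (cyanomethyl)phosphonate (NaH, THF) would give the dienenitrile (2E,4E)-3-methyl-5-[2-methyl-5-(prop-1-en-2-yl)-2-[(triethylsilyl)oxy]cyclopentyl]penta-2,4-dienenitrile F5 (2E isomer separated). DIBAL reduction (toluene, −78 °C) would give the C15 aldehyde (2E,4E)-3-methyl-5-[2-methyl-5-(prop-1-en-2-yl)-2-[(triethylsilyl)oxy]cyclopentyl]penta-2,4-dienal F6.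
- Chain half: 18 would be reduced (NaBH4, MeOH, 0 °C) to apo-12'-lycopenol F7 and converted with PPh3·HBr into the C25 salt (apo-12'-lycopenyl)triphenylphosphonium bromide F8.
- Union: Wittig coupling of F8 with F6 (NaOMe, CH2Cl2/MeOH) would give the triethylsilyl ether of the target F9, and TBAF (THF, 0 °C) would release 20.

Further compounds
F1 | step 5 | 2-iodo-6-methyl-3-(prop-1-en-2-yl)-6-[(triethylsilyl)oxy]cyclohexan-1-ol (I cis to isopropenyl, OH trans to I and cis to OSiEt3) | C=C(C)[C@@H]1CC[C@@](C)(O[Si](CC)(CC)CC)[C@@H](O)[C@@H]1I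
F2 | step 5 | 2-iodo-3-methyl-6-(prop-1-en-2-yl)-3-[(triethylsilyl)oxy]cyclohexan-1-ol (I cis to the neighbouring CH3, OH trans to I) | C=C(C)[C@@H]1CC[C@@](C)(O[Si](CC)(CC)CC)[C@H](I)[C@H]1O
F3 | step 6 | triethyl{[2-[(E)-2-iodoethenyl]-1-methyl-3-(prop-1-en-2-yl)cyclopentyl]oxy}silane (ring centres as in 8) | C=C(C)[C@@H]1CC[C@@](C)(O[Si](CC)(CC)CC)[C@@H]1/C=C/I
F4 | step 6 | {[2-[(1E)-3-ethoxybuta-1,3-dien-1-yl]-1-methyl-3-(prop-1-en-2-yl)cyclopentyl]oxy}triethylsilane (ring centres as in 8) | C=C(C)[C@@H]1CC[C@@](C)(O[Si](CC)(CC)CC)[C@@H]1/C=C/C(=C)OCC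
F5 | step 8 | (2E,4E)-3-methyl-5-[(1R,2R,5R)-2-methyl-5-(prop-1-en-2-yl)-2-[(triethylsilyl)oxy]cyclopentyl]penta-2,4-dienenitrile | C=C(C)[C@@H]1CC[C@@](C)(O[Si](CC)(CC)CC)[C@@H]1/C=C/C(C)=C/C#N
F6 | step 8 | (2E,4E)-3-methyl-5-[(1R,2R,5R)-2-methyl-5-(prop-1-en-2-yl)-2-[(triethylsilyl)oxy]cyclopentyl]penta-2,4-dienal | C=C(C)[C@@H]1CC[C@@](C)(O[Si](CC)(CC)CC)[C@@H]1/C=C/C(C)=C/C=O
F7 | step 8 | apo-12'-lycopenol, (2E,4E,6E,8E,10E,12E,14E)-2,7,11,15,19-pentamethylicosa-2,4,6,8,10,12,14,18-octaen-1-ol | OC/C(C)=C/C=C/C=C(C)/C=C/C=C(C)/C=C/C=C(\C)CCC=C(C)C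
F8 | step 8 | [(2E,4E,6E,8E,10E,12E,14E)-2,7,11,15,19-pentamethylicosa-2,4,6,8,10,12,14,18-octaen-1-yl]triphenylphosphonium bromide | [Br-].c1ccccc1[P+](c1ccccc1)(c1ccccc1)C/C(C)=C/C=C/C=C(C)/C=C/C=C(C)/C=C/C=C(\C)CCC=C(C)C
F9 | step 8 | triethylsilyl ether of 20 | C=C(C)[C@@H]1CC[C@@](C)(O[Si](CC)(CC)CC)[C@@H]1/C=C/C(C)=C/C=C/C(C)=C/C=C/C=C(C)/C=C/C=C(C)/C=C/C=C(\C)CCC=C(C)C
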